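## Overview

1. Retrosynthetic cuts, in order: the C2–phenyl bond (flavanone back to a flat chromone and phenylboronic acid); the O1–C2 and C2–C3 bonds (chromone back to an ortho-hydroxyacetophenone and a one-carbon amide acetal); the C8–CH2 bond (back to the acetophenone and a salicyl alcohol); the aryl–acetyl bond (back to 3,4,5-trimethoxyphenol).
2. Enabling feature: in ring C the phenyl-bearing C2 is the beta carbon of the C4 ketone, so the target is the 1,4-adduct of phenyl to an achiral chromone. The C5–C8 substituents of ring A (O, OMe, OMe, CH2Ar) are those of symmetric 3,4,5-trimethoxyphenol, whose ortho-acetyl derivative keeps one open ring carbon, the future C8, beside the phenol that becomes O1.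
3. Forward order: rings A, B (the C2 phenyl) and D (the benzyl arene) are bought as arenes. Ring A is acetylated, ring D is attached through the CH2 by an ortho-quinone methide, and the ring D phenol is capped as a benzyl ether. Ring C is then closed as the chromone, ring B is added at C2, and one Lewis-acid operation frees both phenols.
4. Stereochemistry: the single stereocentre, C2 (S), is set by the chiral pyridine-oxazoline ligand on divalent palladium during conjugate addition to the planar chromone, and is preserved by a cold, base-free final deprotection.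

Key step: step 6

Remark (assumption): the (R) antipode of the tert-butyl pyridine-oxazoline ligand is taken to give the (S)-flavanone, because the (S)-ligand gives (R)-3-aryl-3-methylcyclohexanones and the same facial preference maps onto (R)-flavanone. This is an inference by analogy; a run on parent chromone is to confirm the sense before material is committed.

## Route

Step 1
Reactants: 1 3,4,5-trimethoxyphenol
Product: 2 1-(6-hydroxy-2,3,4-trimethoxyphenyl)ethanone
Conditions: AcOH, BF3·OEt2, 85 °C; then aq. NaOAc
Reagents that add atoms: acetic acid, CC(=O)O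
Why: Boron trifluoride-mediated Friedel–Crafts C-acylation (Nencki type) of an electron-rich phenol goes ortho to the hydroxyl, the two ortho carbons of symmetric 1 are equivalent so only one ketone can form, chelation of the new carbonyl to the phenol stops a second acylation, and the acetate work-up hydrolyses the boron-bound product.

Step 2
Reactants: 3 2-hydroxy-5-methoxybenzaldehyde
Product: 4 2-(hydroxymethyl)-4-methoxyphenol (2-hydroxy-5-methoxybenzyl alcohol)
Conditions: NaBH4, MeOH, 0 °C; H2O work-up
Reagents that add atoms: none
Why: Borohydride reduction of an aromatic aldehyde to the benzylic alcohol is chemoselective, the phenol and aryl methyl ether are inert, and the non-acidic work-up avoids premature loss of water from the acid-sensitive salicyl alcohol.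

Step 3
Reactants: 2 1-(6-hydroxy-2,3,4-trimethoxyphenyl)ethanone; 4 2-hydroxy-5-methoxybenzyl alcohol
Product: 6 1-[2-hydroxy-3-(2-hydroxy-5-methoxybenzyl)-4,5,6-trimethoxyphenyl]ethanone, via ortho-quinone methide 5 (not isolated)
Conditions: ZnCl2, 1,4-dioxane, 100 °C, slow addition of 4 to 2 (1.3 equiv)
Reagents that add atoms: none
Why: ZnCl2 promotes loss of water from 4 to the ortho-quinone methide 5, which is captured in a Friedel–Crafts-type conjugate addition by the single unsubstituted ring carbon of 2 (ortho to its phenol, ortho and para to methoxy groups) with rearomatisation of both rings, as in the known ortho-hydroxybenzylation of ortho-hydroxyaryl ketones, while slow addition of 4 to excess 2 keeps 5 from adding to its own precursor.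

Step 4
Reactants: 6 1-[2-hydroxy-3-(2-hydroxy-5-methoxybenzyl)-4,5,6-trimethoxyphenyl]ethanone
Product: 7 1-{3-[2-(benzyloxy)-5-methoxybenzyl]-2-hydroxy-4,5,6-trimethoxyphenyl}ethanone
Conditions: BnBr (1.05 equiv), K2CO3, acetone, rt
Reagents that add atoms: benzyl bromide, BrCc1ccccc1
Why: Williamson etherification discriminates the two phenols because the ring A hydroxyl is hydrogen-bonded to the acetyl carbonyl and flanked on both sides, so with a weak base and one equivalent of halide at room temperature only the ring D phenoxide should be alkylated.

Step 5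
Reactants: 7 1-{3-[2-(benzyloxy)-5-methoxybenzyl]-2-hydroxy-4,5,6-trimethoxyphenyl}ethanone
Product: 9 8-[2-(benzyloxy)-5-methoxybenzyl]-5,6,7-trimethoxy-4H-chromen-4-one, via enaminone 8 (not isolated)
Conditions: Me2NCH(OMe)2, toluene, 100 °C; concentrate; then conc. HCl, CH2Cl2, 40 °C
Reagents that add atoms: N,N-dimethylformamide dimethyl acetal, COC(OC)N(C)C
Why: Condensation of the methyl ketone with the amide acetal gives enaminone 8, and acid then triggers intramolecular oxa-Michael addition of the ring A phenol to the enaminone beta carbon and elimination of dimethylamine, forming the O1–C2 bond in the standard enaminone chromone synthesis, under which the benzyl and methyl ethers are stable.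

Step 6
Reactants: 9 8-[2-(benzyloxy)-5-methoxybenzyl]-5,6,7-trimethoxy-4H-chromen-4-one; 10 phenylboronic acid
Product: 11 (2S)-8-[2-(benzyloxy)-5-methoxybenzyl]-5,6,7-trimethoxy-2-phenylchroman-4-one
Conditions: Pd(OCOCF3)2 (10 mol %), (R)-t-BuPyOx [(R)-4-tert-butyl-2-(pyridin-2-yl)-4,5-dihydrooxazole] (12 mol %), NH4PF6 (30 mol %), H2O (5 equiv), ClCH2CH2Cl, 60 °C
Reagents that add atoms: none
Why: Transmetalation from boron to the cationic divalent palladium centre bearing the pyridine-oxazoline gives a phenylpalladium species, the C2=C3 bond of 9 coordinates and inserts so that phenyl goes to C2 and palladium ends on the enolate, and water protonates that enolate to release the flavanone and regenerate the catalyst with no change of oxidation state; this is the known palladium/pyridine-oxazoline asymmetric conjugate addition of arylboronic acids to chromones. No ring is closed here, ring C being already in place, so no mode of closure applies. The new stereocentre C2 is set under catalyst control in the insertion step, where the tert-butyl group of the oxazoline leaves only one enantioface of the enone open, and the (R)-ligand is chosen to give (S). The step needs enantiofacial discrimination on a planar substrate and protonation of the palladium enolate faster than beta-hydride elimination to the flavone; the first is secured because 9 is achiral with an unsubstituted, unhindered C2 as the beta carbon of a vinylogous ester, the second by the water in the medium. The substrate is suited because both phenols are capped as ethers, so nothing chelates palladium or opens the pyranone, and the oxygen that serves as O1 was fixed earlier by the single free phenol of 7.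

Step 7
Reactants: 11 (2S)-8-[2-(benzyloxy)-5-methoxybenzyl]-5,6,7-trimethoxy-2-phenylchroman-4-one
Product: 12 (2S)-5-hydroxy-8-(2-hydroxy-5-methoxybenzyl)-6,7-dimethoxy-2-phenylchroman-4-one
Conditions: BCl3, C6HMe5, CH2Cl2, −78 to 0 °C; then ice-water
Reagents that add atoms: none
Why: BCl3 cleaves the aryl benzyl ether at low temperature with pentamethylbenzene as a non-basic benzyl cation trap, and on warming boron chelated between the C4 carbonyl and the C5 oxygen removes the peri methyl group as chloromethane (chelation-directed Lewis-acid demethylation), while the C6, C7 and ring D methyl ethers lack this activation and C2 should keep its configuration because no base is present and the temperature stays at or below 0 °C.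

## Compound list

1 | 3,4,5-trimethoxyphenol | COc1cc(O)cc(OC)c1OC | starting material
2 | 1-(6-hydroxy-2,3,4-trimethoxyphenyl)ethanone | CC(=O)c1c(O)cc(OC)c(OC)c1OC | intermediate
3 | 2-hydroxy-5-methoxybenzaldehyde | COc1ccc(O)c(C=O)c1 | starting material
4 | 2-(hydroxymethyl)-4-methoxyphenol (2-hydroxy-5-methoxybenzyl alcohol) | COc1ccc(O)c(CO)c1 | intermediate
5 | 4-methoxy-6-methylidenecyclohexa-2,4-dien-1-one (ortho-quinone methide) | C=C1C=C(OC)C=CC1=O | intermediate (not isolated)
6 | 1-[2-hydroxy-3-(2-hydroxy-5-methoxybenzyl)-4,5,6-trimethoxyphenyl]ethanone | CC(=O)c1c(O)c(Cc2cc(OC)ccc2O)c(OC)c(OC)c1OC | intermediate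
7 | 1-{3-[2-(benzyloxy)-5-methoxybenzyl]-2-hydroxy-4,5,6-trimethoxyphenyl}ethanone | CC(=O)c1c(O)c(Cc2cc(OC)ccc2OCc2ccccc2)c(OC)c(OC)c1OC | intermediate
8 | (E)-1-{3-[2-(benzyloxy)-5-methoxybenzyl]-2-hydroxy-4,5,6-trimethoxyphenyl}-3-(dimethylamino)prop-2-en-1-one | CN(C)/C=C/C(=O)c1c(O)c(Cc2cc(OC)ccc2OCc2ccccc2)c(OC)c(OC)c1OC | intermediate (not isolated)
9 | 8-[2-(benzyloxy)-5-methoxybenzyl]-5,6,7-trimethoxy-4H-chromen-4-one | O=C1C=COc2c(Cc3cc(OC)ccc3OCc3ccccc3)c(OC)c(OC)c(OC)c12 | intermediate
10 | phenylboronic acid | OB(O)c1ccccc1 | starting material
11 | (2S)-8-[2-(benzyloxy)-5-methoxybenzyl]-5,6,7-trimethoxy-2-phenylchroman-4-one | COc1ccc(OCc2ccccc2)c(Cc2c(OC)c(OC)c(OC)c3c2O[C@H](c2ccccc2)CC3=O)c1 | intermediate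
12 | (2S)-5-hydroxy-8-(2-hydroxy-5-methoxybenzyl)-6,7-dimethoxy-2-phenylchroman-4-one | COc1ccc(O)c(Cc2c(OC)c(OC)c(O)c3c2O[C@H](c2ccccc2)CC3=O)c1 | target

## Step count and risks

Total steps: 7. Longest linear sequence: 6 steps (1 → 2 → 6 → 7 → 9 → 11 → 12; the branch 3 → 4 joins at step 3).

Steps most likely to fail:

Step 3. The quinone methide may add to the free ortho carbon of its own precursor faster than to the acetyl-deactivated, doubly flanked ring carbon of 2, giving oligomers and returning 2. The fallback reverses the order of the two carbon–carbon bond formations. Setting out from 1 and 4, the same ZnCl2-promoted benzylation is run on the far more nucleophilic phenol 1, used in excess (its two ortho carbons are equivalent), to give 2-(2-hydroxy-5-methoxybenzyl)-3,4,5-trimethoxyphenol F1. Acetylation with AcOH and BF3·OEt2 should then go to the one open carbon of ring A, which is activated by its own phenol and two methoxy groups and should outcompete ring D. The route is rejoined at 6.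

Step 6. Insertion into the electron-rich chromone, flanked at C8, may be slow, so that protodeboronation and homocoupling use up the boronic acid. Beta-hydride elimination to the flavone may compete, or the facial preference may be eroded. The fallback sets the stereocentre by resolution instead of by addition. Setting out from 7, Claisen–Schmidt condensation with benzaldehyde (KOH, EtOH) gives the chalcone (E)-1-{3-[2-(benzyloxy)-5-methoxybenzyl]-2-hydroxy-4,5,6-trimethoxyphenyl}-3-phenylprop-2-en-1-one F2. Oxa-Michael cyclisation (NaOAc, EtOH, reflux) then gives racemic 8-[2-(benzyloxy)-5-methoxybenzyl]-5,6,7-trimethoxy-2-phenylchroman-4-one F3. Kinetic resolution by asymmetric transfer hydrogenation with RuCl[(R,R)-TsDPEN](p-cymene) and HCO2H/Et3N, stopped near half conversion, is expected to reduce the (R)-ketone to the cis alcohol (2R,4R)-8-[2-(benzyloxy)-5-methoxybenzyl]-5,6,7-trimethoxy-2-phenylchroman-4-ol F4, which is separated. The unreacted (S)-ketone is 11, where the route is rejoined.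

Step 7. The Lewis acid may open the boron-chelated 5-hydroxyflavanone to its chalcone, which would lower the enantiomeric purity at C2 and allow reclosure through the other phenol. It may also demethylate further at C6. The fallback moves the Lewis-acid operation to the achiral chromone stage, so that the last step is neutral. Setting out from 9, BCl3 and pentamethylbenzene (−78 to 0 °C) give 5-hydroxy-8-(2-hydroxy-5-methoxybenzyl)-6,7-dimethoxy-4H-chromen-4-one F5. Both phenols are then benzylated (BnBr, K2CO3, DMF, 60 °C) to 5-(benzyloxy)-8-[2-(benzyloxy)-5-methoxybenzyl]-6,7-dimethoxy-4H-chromen-4-one F6. The conjugate addition of step 6 with 10 gives (2S)-5-(benzyloxy)-8-[2-(benzyloxy)-5-methoxybenzyl]-6,7-dimethoxy-2-phenylchroman-4-one F7. Hydrogenolysis (H2, Pd/C, EtOAc, rt) removes both benzyl groups and the route is rejoined at 12.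

## Further compounds

F1 | step 3 | 2-(2-hydroxy-5-methoxybenzyl)-3,4,5-trimethoxyphenol | COc1ccc(O)c(Cc2c(O)cc(OC)c(OC)c2OC)c1
F2 | step 6 | (E)-1-{3-[2-(benzyloxy)-5-methoxybenzyl]-2-hydroxy-4,5,6-trimethoxyphenyl}-3-phenylprop-2-en-1-one | O=C(/C=C/c1ccccc1)c1c(O)c(Cc2cc(OC)ccc2OCc2ccccc2)c(OC)c(OC)c1OC
F3 | step 6 | racemic 8-[2-(benzyloxy)-5-methoxybenzyl]-5,6,7-trimethoxy-2-phenylchroman-4-one | COc1ccc(OCc2ccccc2)c(Cc2c(OC)c(OC)c(OC)c3c2OC(c2ccccc2)CC3=O)c1
F4 | step 6 | (2R,4R)-8-[2-(benzyloxy)-5-methoxybenzyl]-5,6,7-trimethoxy-2-phenylchroman-4-ol | COc1ccc(OCc2ccccc2)c(Cc2c(OC)c(OC)c(OC)c3c2O[C@@H](c2ccccc2)C[C@H]3O)c1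
F5 | step 7 | 5-hydroxy-8-(2-hydroxy-5-methoxybenzyl)-6,7-dimethoxy-4H-chromen-4-one | O=C1C=COc2c(Cc3cc(OC)ccc3O)c(OC)c(OC)c(O)c12
F6 | step 7 | 5-(benzyloxy)-8-[2-(benzyloxy)-5-methoxybenzyl]-6,7-dimethoxy-4H-chromen-4-one | O=C1C=COc2c(Cc3cc(OC)ccc3OCc3ccccc3)c(OC)c(OC)c(OCc3ccccc3)c12
F7 | step 7 | (2S)-5-(benzyloxy)-8-[2-(benzyloxy)-5-methoxybenzyl]-6,7-dimethoxy-2-phenylchroman-4-one | COc1ccc(OCc2ccccc2)c(Cc2c(OC)c(OC)c(OCc4ccccc4)c3c2O[C@H](c2ccccc2)CC3=O)c1
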